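**Strategy.** The route rests on cutting ring B (O, C14–C18) at the C17–C18 bond, which joins two carbons that are both electrophilic in a polar precursor. Samarium diiodide turns the C17 methyl ketone into a ketyl that closes onto C18 of an (E)-β-alkoxyacrylate carried on O14. This one operation forms the bond and the ring, sets the equatorial C17 tertiary hydroxyl trans to the C19 arm with its methyl axial, and makes C14/C18 cis. The feature exploited is the vicinal tertiary carbinol (C17)/ether carbon (C18) pair of ring B. The precursor is ring A (C8–C12) carrying a C13–C17 keto chain whose C14 oxygen bears the acrylate (C18–C20).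

Key step: step 14

Remark on numbering: carbons are numbered along the chain from C1 (terminal vinyl CH2) to C29 (CH2N). Ring B is therefore O, C14, C15 (methyl), C16 (CH2), C17 (methyl and hydroxyl), C18 (bears C19); the key step forms C17–C18, and its precursor spans C6–C17 with C18–C20 as the acrylate.

Assumptions:
- (R)-TRIP, (R)-3,3′-bis(2,4,6-triisopropylphenyl)-1,1′-binaphthyl-2,2′-diyl hydrogen phosphate, is taken to transfer allyl or crotyl from a pinacol boronate to the Re face of an aldehyde (the sense that turns benzaldehyde into (R)-1-phenylbut-3-en-1-ol), and (S)-TRIP to the Si face.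
- (R,R)-Taniaphos (a ferrocene-based diphosphine) is taken to be the enantiomer that turns cinnamyl bromide into (S)-3-phenylbut-1-ene; the same facial sense gives 20R here.
- Compounds 4, 31, 37 and 47 are taken as commercially available.

## Route

**Ring A and the key-step precursor (steps 1–13)**

Step 1
Reactants: 1 methyl (S)-3-hydroxy-2-methylpropanoate
Product: 2 methyl (S)-3-[(tert-butyldiphenylsilyl)oxy]-2-methylpropanoate
Conditions: TBDPSCl, imidazole, CH2Cl2, 0 °C → rt
Reagents that add atoms: tert-butyl(chloro)diphenylsilane, CC(C)(C)[Si](Cl)(c1ccccc1)c1ccccc1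
Why: Silyl ether formation at the primary hydroxyl; TBDPS is chosen because it must survive trifluoroacetic acid in step 5, and C7 is taken unchanged from the chiral pool.

Step 2
Reactants: 2 methyl (S)-3-[(tert-butyldiphenylsilyl)oxy]-2-methylpropanoate
Product: 3 (S)-3-[(tert-butyldiphenylsilyl)oxy]-2-methylpropanal
Conditions: iBu2AlH (1.05 equiv), CH2Cl2, −78 °C; Rochelle salt work-up; used crude
Reagents that add atoms: none
Why: Partial ester reduction through an aluminium hemiacetal that is stable at −78 °C; immediate use should keep C7 from epimerising.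

Step 3
Reactants: 3 (S)-3-[(tert-butyldiphenylsilyl)oxy]-2-methylpropanal; 4 allylboronic acid pinacol ester
Product: 5 (2S,3R)-1-[(tert-butyldiphenylsilyl)oxy]-2-methylhex-5-en-3-ol
Conditions: (R)-TRIP (5 mol %), 4 Å MS, toluene, −30 °C
Reagents that add atoms: none
Why: Chiral phosphoric acid-catalysed allylboration through a closed chair transition state in which the catalyst directs allyl to the Re face of the aldehyde, so C8 is set R (anti to the C7 methyl) under catalyst control.

Step 4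
Reactants: 5 (2S,3R)-1-[(tert-butyldiphenylsilyl)oxy]-2-methylhex-5-en-3-ol; 6 ethyl propiolate
Product: 7 ethyl (E)-3-{[(2S,3R)-1-[(tert-butyldiphenylsilyl)oxy]-2-methylhex-5-en-3-yl]oxy}acrylate
Conditions: N-methylmorpholine (0.3 equiv), CH2Cl2, rt
Reagents that add atoms: none
Why: Amine-catalysed oxa-Michael addition of the alcohol to the ynoate, which should give the (E)-β-alkoxyacrylate.

Step 5
Reactants: 7 ethyl (E)-3-{[(2S,3R)-1-[(tert-butyldiphenylsilyl)oxy]-2-methylhex-5-en-3-yl]oxy}acrylate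
Product: 9 ring A hydroxy ester (all-cis C8–C12 tetrahydropyran with C10 hydroxyl and CH2CO2Et on C12), via ring A trifluoroacetate 8 (not isolated)
Conditions: CF3CO2H (15 equiv), CH2Cl2, 0 °C → rt; evaporate; then K2CO3 (0.2 equiv), EtOH, 0 °C
Reagents that add atoms: trifluoroacetic acid, OC(=O)C(F)(F)F
Why: Prins cyclization of an enol ether: protonation at the acrylate α-carbon gives the C12 oxocarbenium ion, the C10=C11 alkene attacks it through a chair with both side chains equatorial, and trifluoroacetate traps the C10 cation equatorially, so C10 and C12 are set all-cis to C8 before ethanolysis frees the alcohol.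

Step 6
Reactants: 9 ring A hydroxy ester
Product: 10 ring A methyl ether ester (C10 methoxy)
Conditions: Me3O·BF4, 1,8-bis(dimethylamino)naphthalene, 4 Å MS, CH2Cl2, rt
Reagents that add atoms: trimethyloxonium tetrafluoroborate, C[O+](C)C.F[B-](F)(F)F
Why: O-methylation with a Meerwein salt under non-basic conditions, which avoids E1cB opening of the β-alkoxy ester.

Step 7
Reactants: 10 ring A methyl ether ester
Product: 11 ring A C14 aldehyde
Conditions: iBu2AlH (1.1 equiv), CH2Cl2, −78 °C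
Reagents that add atoms: none
Why: Partial reduction of the ester to the aldehyde at low temperature.

Step 8
Reactants: 11 ring A C14 aldehyde; 12 (E)-crotylboronic acid pinacol ester
Product: 13 C14,C15-anti homoallylic alcohol (C6–C17)
Conditions: (S)-TRIP (5 mol %), 4 Å MS, toluene, −30 °C
Reagents that add atoms: none
Why: Chiral phosphoric acid-catalysed crotylboration: the (E)-boronate reacts through a chair transition state to give the anti C14-hydroxyl/C15-methyl pair, and the catalyst directs attack to the Si face, setting C14 and C15 as in the target.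

Step 9
Reactants: 13 C14,C15-anti homoallylic alcohol; 6 ethyl propiolate
Product: 14 O14 (E)-β-alkoxyacrylate of 13
Conditions: N-methylmorpholine (0.5 equiv), CH2Cl2, rt
Reagents that add atoms: none
Why: Amine-catalysed oxa-Michael addition to the ynoate, installing C18–C20 on O14 as the (E)-enol ether.

Step 10
Reactants: 14 O14 (E)-β-alkoxyacrylate
Product: 16 C17 primary alcohol, via B-alkyl-9-BBN adduct 15 (not isolated)
Conditions: 9-BBN (1.5 equiv), THF, 0 °C → rt; then 30% H2O2, aq. NaOAc, 0 °C → rt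
Reagents that add atoms: hydrogen peroxide, OO
Why: Hydroboration–oxidation: the bulky dialkylborane adds to the terminal carbon of the only monosubstituted alkene and should leave the push–pull acrylate alone, and buffered peroxide replaces boron by hydroxyl.

Step 11
Reactants: 16 C17 primary alcohol
Product: 17 C17 aldehyde
Conditions: Dess–Martin periodinane, CH2Cl2, rt
Reagents that add atoms: none
Why: Dess–Martin oxidation of a primary alcohol; the α-carbon (C16) is not stereogenic.

Step 12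
Reactants: 17 C17 aldehyde
Product: 18 C17 secondary alcohol (both C17 epimers)
Conditions: MeMgBr (1.1 equiv), THF, −78 °C
Reagents that add atoms: methylmagnesium bromide, C[Mg]Br
Why: Grignard addition to the aldehyde, which should react at −78 °C well before the vinylogous carbonate ester; the uncontrolled carbinol centre is erased in step 13.

Step 13
Reactants: 18 C17 secondary alcohol
Product: 19 ring A keto β-alkoxyacrylate (key-step precursor, C6–C17 with C18–C20 as acrylate)
Conditions: Dess–Martin periodinane, CH2Cl2, rt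
Reagents that add atoms: none
Why: Dess–Martin oxidation of the secondary alcohol to the C17 methyl ketone.

**Key step (step 14)**

Step 14
Reactants: 19 ring A keto β-alkoxyacrylate
Product: 20 bis-pyran C20 ethyl ester with free C17 hydroxyl
Conditions: SmI2 (3 equiv, 0.1 M in THF), MeOH (3 equiv), THF, 0 °C
Reagents that add atoms: none
Why: Samarium diiodide (divalent samarium) transfers one electron to the C17 ketone; the trivalent samarium ketyl, held by chelation to the acrylate carbonyl, adds to C18 (the β-carbon of the s-trans (E)-β-alkoxyacrylate), and a second electron gives a samarium enolate that methanol protonates. The closest known reaction type is the SmI2-induced reductive cyclization of carbonyl-tethered β-alkoxyacrylates to 2,6-cis-3-hydroxytetrahydropyrans, a ketyl–olefin radical cyclization. Ring B (O, C14–C18) closes in the 6-exo-trig mode through a chair. C18 is set cis to C14 because the acrylate and the C13 chain both sit equatorial on that chair, with the C15 methyl equatorial as well; C17 is set by the samarium chelate, which holds the ketyl oxygen equatorial (trans to the C19 arm) and leaves the methyl axial. The step needs cyclization to outrun simple ketone reduction and pinacol coupling and needs a single chair; the tethered electron-poor alkene, its (E) geometry and the equatorial substituents at C14 and C15 should secure both. Two electrophilic carbons are thus joined by polarity reversal in one operation.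

**From the key-step product to the C6–C21 sulfone (steps 15–23)**

Step 15
Reactants: 20 bis-pyran C20 ethyl ester
Product: 21 C17 triethylsilyl ether of 20
Conditions: Et3SiOTf, 2,6-lutidine, CH2Cl2, −78 → 0 °C
Reagents that add atoms: triethylsilyl trifluoromethanesulfonate, CC[Si](CC)(CC)OS(=O)(=O)C(F)(F)F
Why: Silylation of the tertiary alcohol with a silyl triflate, so that the later C20 and C21 aldehydes cannot form lactols or undergo oxa-Michael closure.

Step 16
Reactants: 21 C17 triethylsilyl ether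
Product: 22 C20 aldehyde
Conditions: iBu2AlH (1.1 equiv), CH2Cl2, −78 °C
Reagents that add atoms: none
Why: Partial reduction of the ester to the aldehyde at low temperature.

Step 17
Reactants: 22 C20 aldehyde
Product: 23 (E)-enoate (C20=C21, C22 ethyl ester)
Conditions: Ph3P=CHCO2Et, CH2Cl2, rt
Reagents that add atoms: ethyl (triphenylphosphoranylidene)acetate, CCOC(=O)C=P(c1ccccc1)(c1ccccc1)c1ccccc1
Why: Wittig olefination with a stabilised ylide, E-selective and neutral, so the β-alkoxy aldehyde should not open by E1cB elimination.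

Step 18
Reactants: 23 (E)-enoate
Product: 24 (E)-allylic alcohol (C22 hydroxyl)
Conditions: iBu2AlH (2.5 equiv), CH2Cl2, −78 °C
Reagents that add atoms: none
Why: 1,2-Reduction of the enoate to the allylic alcohol by the aluminium hydride.

Step 19
Reactants: 24 (E)-allylic alcohol
Product: 25 (E)-allylic bromide (C22 bromide)
Conditions: CBr4, PPh3, CH2Cl2, 0 °C
Reagents that add atoms: carbon tetrabromide, BrC(Br)(Br)Br
Why: Appel bromination, SN2 at the primary allylic carbon under neutral conditions.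

Step 20
Reactants: 25 (E)-allylic bromide
Product: 26 C20-methyl terminal alkene (20R, C21=C22)
Conditions: MeMgBr (1.3 equiv, slow addition), CuBr·SMe2 (3 mol %), (R,R)-Taniaphos (3.3 mol %), CH2Cl2, −75 °C
Reagents that add atoms: methylmagnesium bromide, C[Mg]Br
Why: Copper-catalysed asymmetric allylic alkylation in the SN2′ sense: the chiral diphosphine–copper methyl species adds at the γ-carbon C20 anti to bromide, and the ligand controls the face, setting C20 R under catalyst control.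

Step 21
Reactants: 26 C20-methyl terminal alkene
Product: 28 C21 primary alcohol, via C21–C22 ozonide 27 (not isolated)
Conditions: O3, CH2Cl2, −78 °C; then NaBH4, MeOH, −78 °C → rt
Reagents that add atoms: ozone, [O-][O+]=O
Why: Ozonolysis with reductive work-up of the only alkene; hydride reduces the ozonide straight to the alcohol, which avoids handling an epimerisable α-methyl aldehyde at C20.

Step 22
Reactants: 28 C21 primary alcohol
Product: 29 C21 1-phenyl-1H-tetrazol-5-yl sulfide
Conditions: 1-phenyl-1H-tetrazole-5-thiol, PPh3, iPrO2CN=NCO2iPr, THF, 0 °C → rt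
Reagents that add atoms: 1-phenyl-1H-tetrazole-5-thiol, Sc1nnnn1-c1ccccc1
Why: Mitsunobu thioetherification of the primary alcohol; C20 is not involved.

Step 23
Reactants: 29 C21 sulfide
Product: 30 C21 1-phenyl-1H-tetrazol-5-yl sulfone (fragment C6–C21)
Conditions: 3-chloroperbenzoic acid (3 equiv), NaHCO3, CH2Cl2, 0 °C → rt
Reagents that add atoms: 3-chloroperbenzoic acid, OOC(=O)c1cccc(Cl)c1
Why: Peracid oxidation of sulfide to sulfone; the substrate carries no alkene at this stage.

**Fragment C22–C29 (steps 24–29)**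

Step 24
Reactants: 31 ethyl (S)-4-chloro-3-hydroxybutanoate
Product: 32 ethyl (S)-4-azido-3-hydroxybutanoate
Conditions: NaN3, DMF, 80 °C
Reagents that add atoms: sodium azide, [Na+].[N-]=[N+]=[N-]
Why: SN2 displacement of the primary chloride by azide; C28 comes unchanged from the chiral pool.

Step 25
Reactants: 32 ethyl (S)-4-azido-3-hydroxybutanoate
Product: 33 ethyl (S)-4-azido-3-[(triisopropylsilyl)oxy]butanoate
Conditions: iPr3SiOTf, 2,6-lutidine, CH2Cl2, 0 °C
Reagents that add atoms: triisopropylsilyl trifluoromethanesulfonate, CC(C)[Si](OS(=O)(=O)C(F)(F)F)(C(C)C)C(C)C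
Why: Silylation with a silyl triflate; the hindered TIPS ether is meant to outlast every later fluoride step except the last.

Step 26
Reactants: 33 ethyl (S)-4-azido-3-[(triisopropylsilyl)oxy]butanoate
Product: 34 (S)-4-azido-3-[(triisopropylsilyl)oxy]butanal
Conditions: iBu2AlH (1.1 equiv), CH2Cl2, −78 °C
Reagents that add atoms: none
Why: Partial ester reduction at −78 °C, where the alkyl azide should be inert to the hydride.

Step 27
Reactants: 34 (S)-4-azido-3-[(triisopropylsilyl)oxy]butanal; 4 allylboronic acid pinacol ester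
Product: 35 (4R,6S)-7-azido-6-[(triisopropylsilyl)oxy]hept-1-en-4-ol
Conditions: (R)-TRIP (5 mol %), 4 Å MS, toluene, −30 °C
Reagents that add atoms: none
Why: Chiral phosphoric acid-catalysed allylboration with Re-face delivery, setting C26 R (1,3-anti to C28) under catalyst control.

Step 28
Reactants: 35 (4R,6S)-7-azido-6-[(triisopropylsilyl)oxy]hept-1-en-4-ol
Product: 36 (4R,6S)-7-azido-4-[(triethylsilyl)oxy]-6-[(triisopropylsilyl)oxy]hept-1-ene
Conditions: Et3SiCl, imidazole, CH2Cl2, 0 °C → rt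
Reagents that add atoms: chlorotriethylsilane, CC[Si](Cl)(CC)CC
Why: Silyl ether formation; the labile TES group marks the C26 oxygen for later release together with the C6 oxygen.

Step 29
Reactants: 36 (4R,6S)-7-azido-4-[(triethylsilyl)oxy]-6-[(triisopropylsilyl)oxy]hept-1-ene; 37 methacrolein
Product: 38 (2E,5R,7S)-8-azido-2-methyl-5-[(triethylsilyl)oxy]-7-[(triisopropylsilyl)oxy]oct-2-enal (fragment C22–C29)
Conditions: methacrolein (10 equiv), second-generation Hoveyda–Grubbs catalyst RuCl2(H2IMes)(=CH-C6H4-2-OiPr) (5 mol %), CH2Cl2, 40 °C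
Reagents that add atoms: none
Why: Olefin cross-metathesis of a terminal alkene with a 1,1-disubstituted enal, which should give the (E)-trisubstituted C23=C24 bond under thermodynamic control with loss of ethene.

**Fragment union and endgame (steps 30–38)**

Step 30
Reactants: 30 C21 sulfone (fragment C6–C21); 38 enal (fragment C22–C29)
Product: 39 fully protected (21E,23E)-diene (C6–C29)
Conditions: 30, KN(SiMe3)2 (1.1 equiv), DME, −60 °C, 30 min; then 38, −60 °C → rt
Reagents that add atoms: none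
Why: Julia–Kocienski olefination: the potassium sulfonyl carbanion adds to the enal and Smiles rearrangement with loss of SO2 and tetrazololate forms C21=C22, expected E for a phenyltetrazolyl sulfone with potassium in DME; C20 is β to the anion and cannot epimerise.

Step 31
Reactants: 39 fully protected diene
Product: 40 C6,C26-diol (C17 TES and C28 TIPS ethers retained)
Conditions: Bu4NF (4 equiv), AcOH (4 equiv), THF, 0 °C → rt
Reagents that add atoms: none
Why: Acetic acid-buffered fluoride desilylation: the unhindered primary TBDPS ether and the secondary TES ether should cleave, while the tertiary TES and secondary TIPS ethers, both far more hindered, should stay.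

Step 32
Reactants: 40 C6,C26-diol
Product: 41 C6 aldehyde (C26 hydroxyl free)
Conditions: TEMPO (0.2 equiv), PhI(OAc)2 (1.3 equiv), CH2Cl2, rt
Reagents that add atoms: none
Why: TEMPO-catalysed oxidation, in which the oxoammonium salt is strongly selective for the primary over the secondary hydroxyl; the mild conditions should leave C7 intact.

Step 33
Reactants: 41 C6 aldehyde
Product: 42 (5E)-C4 enal (C5 methyl)
Conditions: Ph3P=C(CH3)CHO (3 equiv), toluene, 80 °C
Reagents that add atoms: 2-(triphenylphosphoranylidene)propanal, CC(C=O)=P(c1ccccc1)(c1ccccc1)c1ccccc1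
Why: Wittig olefination with a stabilised formyl ylide, E-selective for the trisubstituted C5=C6 bond under neutral conditions.

Step 34
Reactants: 42 (5E)-C4 enal
Product: 43 west triene with free C26 hydroxyl
Conditions: CH2=CHCH2P(O)Ph2 (3.5 equiv), n-BuLi (3.4 equiv), THF, −78 °C; HMPA (7 equiv); then 42, −78 °C → rt
Reagents that add atoms: allyldiphenylphosphine oxide, C=CCP(=O)(c1ccccc1)c1ccccc1
Why: Horner–Wittig olefination: the lithiated allylphosphine oxide adds through its α-carbon to the aldehyde and the adduct loses lithium diphenylphosphinate in the presence of HMPA to give the (E)-C3=C4 bond of the terminal diene; the free C26 hydroxyl only consumes one equivalent of base.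

Step 35
Reactants: 43 west triene with free C26 hydroxyl
Product: 45 C26 carbamate, via N-trichloroacetyl carbamate 44 (not isolated)
Conditions: Cl3CC(O)NCO (1.5 equiv), CH2Cl2, 0 °C; then K2CO3 (0.3 equiv), MeOH, 0 °C
Reagents that add atoms: trichloroacetyl isocyanate, O=C=NC(=O)C(Cl)(Cl)Cl
Why: Carbamoylation with an acyl isocyanate followed by methanolysis of the trichloroacetyl group; C26 carries the only free hydroxyl.

Step 36
Reactants: 45 C26 carbamate
Product: 46 azido diol (C17 and C28 hydroxyls free)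
Conditions: HF·pyridine, pyridine, THF, 0 °C → rt
Reagents that add atoms: none
Why: Buffered acidic fluoride desilylation of the tertiary TES and secondary TIPS ethers, run before the acid-labile enol ether amide is introduced and without an alkoxide that could shift the carbamate.

Step 37
Reactants: 47 methyl 2-methoxyacrylate
Product: 48 2-methoxyacrylic acid
Conditions: LiOH·H2O, THF/H2O, 0 °C; then 1 M HCl to pH 2; used at once
Reagents that add atoms: lithium hydroxide, [Li+].[OH-]
Why: Ester saponification by acyl–oxygen cleavage; the acid is used directly to avoid polymerisation.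

Step 38
Reactants: 46 azido diol; 48 2-methoxyacrylic acid
Product: 51 CNP0220268.1, via iminophosphorane 49 (not isolated), via C29 amine 50 (not isolated)
Conditions: PMe3 (2 equiv), THF/H2O (10:1), rt; evaporate; then 48, EDC·HCl, HOBt (0.2 equiv), CH2Cl2/DMF, 0 °C → rt
Reagents that add atoms: none
Why: Staudinger reduction followed in the same flask by carbodiimide-mediated amide coupling; the primary amine should be acylated far faster than the secondary and tertiary alcohols or the carbamate nitrogen.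

## Compound list

1 | methyl (S)-3-hydroxy-2-methylpropanoate | OC[C@H](C)C(=O)OC | starting material
2 | methyl (S)-3-[(tert-butyldiphenylsilyl)oxy]-2-methylpropanoate | CC(C)(C)[Si](c1ccccc1)(c2ccccc2)OC[C@H](C)C(=O)OC | intermediate
3 | (S)-3-[(tert-butyldiphenylsilyl)oxy]-2-methylpropanal | CC(C)(C)[Si](c1ccccc1)(c2ccccc2)OC[C@H](C)C=O | intermediate
4 | allylboronic acid pinacol ester | C=CCB1OC(C)(C)C(C)(C)O1 | starting material
5 | (2S,3R)-1-[(tert-butyldiphenylsilyl)oxy]-2-methylhex-5-en-3-ol (C6–C11) | CC(C)(C)[Si](c1ccccc1)(c2ccccc2)OC[C@H](C)[C@H](O)CC=C | intermediate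
6 | ethyl propiolate | C#CC(=O)OCC | starting material
7 | ethyl (E)-3-{[(2S,3R)-1-[(tert-butyldiphenylsilyl)oxy]-2-methylhex-5-en-3-yl]oxy}acrylate | CC(C)(C)[Si](c1ccccc1)(c2ccccc2)OC[C@H](C)[C@H](O/C=C/C(=O)OCC)CC=C | intermediate
8 | ring A trifluoroacetate: all-cis tetrahydropyran (C8–C12) with C10 trifluoroacetoxy, CH2CO2Et on C12 and the (S)-1-(TBDPS-oxy)propan-2-yl group on C8 | CC(C)(C)[Si](c1ccccc1)(c2ccccc2)OC[C@H](C)[C@H]3C[C@@H](OC(=O)C(F)(F)F)C[C@@H](CC(=O)OCC)O3 | intermediate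
9 | ring A hydroxy ester: as 8 with free C10 hydroxyl | CC(C)(C)[Si](c1ccccc1)(c2ccccc2)OC[C@H](C)[C@H]3C[C@@H](O)C[C@@H](CC(=O)OCC)O3 | intermediate
10 | ring A methyl ether ester: as 9 with C10 methoxy | CC(C)(C)[Si](c1ccccc1)(c2ccccc2)OC[C@H](C)[C@H]3C[C@@H](OC)C[C@@H](CC(=O)OCC)O3 | intermediate
11 | ring A C14 aldehyde (C6–C14) | CC(C)(C)[Si](c1ccccc1)(c2ccccc2)OC[C@H](C)[C@H]3C[C@@H](OC)C[C@@H](CC=O)O3 | intermediate
12 | (E)-crotylboronic acid pinacol ester | C/C=C/CB1OC(C)(C)C(C)(C)O1 | starting material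
13 | C14,C15-anti homoallylic alcohol (C6–C17; C14 hydroxyl, C15 methyl, C16=C17 vinyl; configurations as in the target) | CC(C)(C)[Si](c1ccccc1)(c2ccccc2)OC[C@H](C)[C@H]3C[C@@H](OC)C[C@@H](C[C@@H](O)[C@@H](C)C=C)O3 | intermediate
14 | O14 (E)-β-alkoxyacrylate of 13 | CC(C)(C)[Si](c1ccccc1)(c2ccccc2)OC[C@H](C)[C@H]3C[C@@H](OC)C[C@@H](C[C@@H](O/C=C/C(=O)OCC)[C@@H](C)C=C)O3 | intermediate
15 | B-alkyl-9-BBN adduct at C17 | CC(C)(C)[Si](c1ccccc1)(c2ccccc2)OC[C@H](C)[C@H]3C[C@@H](OC)C[C@@H](C[C@@H](O/C=C/C(=O)OCC)[C@@H](C)CCB4C5CCCC4CCC5)O3 | intermediate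
16 | C17 primary alcohol | CC(C)(C)[Si](c1ccccc1)(c2ccccc2)OC[C@H](C)[C@H]3C[C@@H](OC)C[C@@H](C[C@@H](O/C=C/C(=O)OCC)[C@@H](C)CCO)O3 | intermediate
17 | C17 aldehyde | CC(C)(C)[Si](c1ccccc1)(c2ccccc2)OC[C@H](C)[C@H]3C[C@@H](OC)C[C@@H](C[C@@H](O/C=C/C(=O)OCC)[C@@H](C)CC=O)O3 | intermediate
18 | C17 secondary alcohol (both C17 epimers) | CC(C)(C)[Si](c1ccccc1)(c2ccccc2)OC[C@H](C)[C@H]3C[C@@H](OC)C[C@@H](C[C@@H](O/C=C/C(=O)OCC)[C@@H](C)CC(C)O)O3 | intermediate
19 | ring A keto β-alkoxyacrylate (key-step precursor; C6–C17, C18–C20 as acrylate) | CC(C)(C)[Si](c1ccccc1)(c2ccccc2)OC[C@H](C)[C@H]3C[C@@H](OC)C[C@@H](C[C@@H](O/C=C/C(=O)OCC)[C@@H](C)CC(C)=O)O3 | intermediate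
20 | bis-pyran C20 ethyl ester with free C17 hydroxyl (key-step product) | CC(C)(C)[Si](c1ccccc1)(c2ccccc2)OC[C@H](C)[C@H]3C[C@@H](OC)C[C@@H](C[C@H]4O[C@@H](CC(=O)OCC)[C@](C)(O)C[C@@H]4C)O3 | intermediate
21 | C17 triethylsilyl ether of 20 | CC(C)(C)[Si](c1ccccc1)(c2ccccc2)OC[C@H](C)[C@H]3C[C@@H](OC)C[C@@H](C[C@H]4O[C@@H](CC(=O)OCC)[C@](C)(O[Si](CC)(CC)CC)C[C@@H]4C)O3 | intermediate
22 | C20 aldehyde | CC(C)(C)[Si](c1ccccc1)(c2ccccc2)OC[C@H](C)[C@H]3C[C@@H](OC)C[C@@H](C[C@H]4O[C@@H](CC=O)[C@](C)(O[Si](CC)(CC)CC)C[C@@H]4C)O3 | intermediate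
23 | (E)-enoate (C20=C21, C22 ethyl ester) | CC(C)(C)[Si](c1ccccc1)(c2ccccc2)OC[C@H](C)[C@H]3C[C@@H](OC)C[C@@H](C[C@H]4O[C@@H](C/C=C/C(=O)OCC)[C@](C)(O[Si](CC)(CC)CC)C[C@@H]4C)O3 | intermediate
24 | (E)-allylic alcohol (C22 hydroxyl) | CC(C)(C)[Si](c1ccccc1)(c2ccccc2)OC[C@H](C)[C@H]3C[C@@H](OC)C[C@@H](C[C@H]4O[C@@H](C/C=C/CO)[C@](C)(O[Si](CC)(CC)CC)C[C@@H]4C)O3 | intermediate
25 | (E)-allylic bromide (C22 bromide) | CC(C)(C)[Si](c1ccccc1)(c2ccccc2)OC[C@H](C)[C@H]3C[C@@H](OC)C[C@@H](C[C@H]4O[C@@H](C/C=C/CBr)[C@](C)(O[Si](CC)(CC)CC)C[C@@H]4C)O3 | intermediate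
26 | C20-methyl terminal alkene (20R; C21=C22) | CC(C)(C)[Si](c1ccccc1)(c2ccccc2)OC[C@H](C)[C@H]3C[C@@H](OC)C[C@@H](C[C@H]4O[C@@H](C[C@@H](C)C=C)[C@](C)(O[Si](CC)(CC)CC)C[C@@H]4C)O3 | intermediate
27 | C21–C22 ozonide (1,2,4-trioxolane) | CC(C)(C)[Si](c1ccccc1)(c2ccccc2)OC[C@H](C)[C@H]3C[C@@H](OC)C[C@@H](C[C@H]4O[C@@H](C[C@@H](C)C5OCOO5)[C@](C)(O[Si](CC)(CC)CC)C[C@@H]4C)O3 | intermediate
28 | C21 primary alcohol | CC(C)(C)[Si](c1ccccc1)(c2ccccc2)OC[C@H](C)[C@H]3C[C@@H](OC)C[C@@H](C[C@H]4O[C@@H](C[C@@H](C)CO)[C@](C)(O[Si](CC)(CC)CC)C[C@@H]4C)O3 | intermediate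
29 | C21 1-phenyl-1H-tetrazol-5-yl sulfide | CC(C)(C)[Si](c1ccccc1)(c2ccccc2)OC[C@H](C)[C@H]3C[C@@H](OC)C[C@@H](C[C@H]4O[C@@H](C[C@@H](C)CSc5nnnn5-c6ccccc6)[C@](C)(O[Si](CC)(CC)CC)C[C@@H]4C)O3 | intermediate
30 | C21 1-phenyl-1H-tetrazol-5-yl sulfone (fragment C6–C21) | CC(C)(C)[Si](c1ccccc1)(c2ccccc2)OC[C@H](C)[C@H]3C[C@@H](OC)C[C@@H](C[C@H]4O[C@@H](C[C@@H](C)CS(=O)(=O)c5nnnn5-c6ccccc6)[C@](C)(O[Si](CC)(CC)CC)C[C@@H]4C)O3 | intermediate
31 | ethyl (S)-4-chloro-3-hydroxybutanoate | CCOC(=O)C[C@H](O)CCl | starting material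
32 | ethyl (S)-4-azido-3-hydroxybutanoate | CCOC(=O)C[C@H](O)CN=[N+]=[N-] | intermediate
33 | ethyl (S)-4-azido-3-[(triisopropylsilyl)oxy]butanoate | CCOC(=O)C[C@H](O[Si](C(C)C)(C(C)C)C(C)C)CN=[N+]=[N-] | intermediate
34 | (S)-4-azido-3-[(triisopropylsilyl)oxy]butanal | O=CC[C@H](O[Si](C(C)C)(C(C)C)C(C)C)CN=[N+]=[N-] | intermediate
35 | (4R,6S)-7-azido-6-[(triisopropylsilyl)oxy]hept-1-en-4-ol | C=CC[C@@H](O)C[C@H](O[Si](C(C)C)(C(C)C)C(C)C)CN=[N+]=[N-] | intermediate
36 | (4R,6S)-7-azido-4-[(triethylsilyl)oxy]-6-[(triisopropylsilyl)oxy]hept-1-ene | C=CC[C@@H](O[Si](CC)(CC)CC)C[C@H](O[Si](C(C)C)(C(C)C)C(C)C)CN=[N+]=[N-] | intermediate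
37 | methacrolein | CC(=C)C=O | starting material
38 | (2E,5R,7S)-8-azido-2-methyl-5-[(triethylsilyl)oxy]-7-[(triisopropylsilyl)oxy]oct-2-enal (fragment C22–C29) | O=C/C(C)=C/C[C@@H](O[Si](CC)(CC)CC)C[C@H](O[Si](C(C)C)(C(C)C)C(C)C)CN=[N+]=[N-] | intermediate
39 | fully protected (21E,23E)-diene (C6 TBDPS, C17 TES, C26 TES, C28 TIPS, C29 azide) | CC(C)(C)[Si](c1ccccc1)(c2ccccc2)OC[C@H](C)[C@H]3C[C@@H](OC)C[C@@H](C[C@H]4O[C@@H](C[C@@H](C)/C=C/C(C)=C/C[C@@H](O[Si](CC)(CC)CC)C[C@H](O[Si](C(C)C)(C(C)C)C(C)C)CN=[N+]=[N-])[C@](C)(O[Si](CC)(CC)CC)C[C@@H]4C)O3 | intermediate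
40 | C6,C26-diol (C17 TES, C28 TIPS, C29 azide) | OC[C@H](C)[C@H]3C[C@@H](OC)C[C@@H](C[C@H]4O[C@@H](C[C@@H](C)/C=C/C(C)=C/C[C@@H](O)C[C@H](O[Si](C(C)C)(C(C)C)C(C)C)CN=[N+]=[N-])[C@](C)(O[Si](CC)(CC)CC)C[C@@H]4C)O3 | intermediate
41 | C6 aldehyde with free C26 hydroxyl | O=C[C@H](C)[C@H]3C[C@@H](OC)C[C@@H](C[C@H]4O[C@@H](C[C@@H](C)/C=C/C(C)=C/C[C@@H](O)C[C@H](O[Si](C(C)C)(C(C)C)C(C)C)CN=[N+]=[N-])[C@](C)(O[Si](CC)(CC)CC)C[C@@H]4C)O3 | intermediate
42 | (5E)-C4 enal with C5 methyl | O=C/C(C)=C/[C@H](C)[C@H]3C[C@@H](OC)C[C@@H](C[C@H]4O[C@@H](C[C@@H](C)/C=C/C(C)=C/C[C@@H](O)C[C@H](O[Si](C(C)C)(C(C)C)C(C)C)CN=[N+]=[N-])[C@](C)(O[Si](CC)(CC)CC)C[C@@H]4C)O3 | intermediate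
43 | west triene with free C26 hydroxyl | C=C/C=C/C(C)=C/[C@H](C)[C@H]3C[C@@H](OC)C[C@@H](C[C@H]4O[C@@H](C[C@@H](C)/C=C/C(C)=C/C[C@@H](O)C[C@H](O[Si](C(C)C)(C(C)C)C(C)C)CN=[N+]=[N-])[C@](C)(O[Si](CC)(CC)CC)C[C@@H]4C)O3 | intermediate
44 | C26 N-trichloroacetyl carbamate | C=C/C=C/C(C)=C/[C@H](C)[C@H]3C[C@@H](OC)C[C@@H](C[C@H]4O[C@@H](C[C@@H](C)/C=C/C(C)=C/C[C@@H](OC(=O)NC(=O)C(Cl)(Cl)Cl)C[C@H](O[Si](C(C)C)(C(C)C)C(C)C)CN=[N+]=[N-])[C@](C)(O[Si](CC)(CC)CC)C[C@@H]4C)O3 | intermediate
45 | C26 carbamate (C17 TES, C28 TIPS, C29 azide) | C=C/C=C/C(C)=C/[C@H](C)[C@H]3C[C@@H](OC)C[C@@H](C[C@H]4O[C@@H](C[C@@H](C)/C=C/C(C)=C/C[C@@H](OC(N)=O)C[C@H](O[Si](C(C)C)(C(C)C)C(C)C)CN=[N+]=[N-])[C@](C)(O[Si](CC)(CC)CC)C[C@@H]4C)O3 | intermediate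
46 | azido diol (C17 and C28 hydroxyls free, C26 carbamate) | C=C/C=C/C(C)=C/[C@H](C)[C@H]3C[C@@H](OC)C[C@@H](C[C@H]4O[C@@H](C[C@@H](C)/C=C/C(C)=C/C[C@@H](OC(N)=O)C[C@H](O)CN=[N+]=[N-])[C@](C)(O)C[C@@H]4C)O3 | intermediate
47 | methyl 2-methoxyacrylate | COC(=C)C(=O)OC | starting material
48 | 2-methoxyacrylic acid | COC(=C)C(O)=O | intermediate
49 | C29 trimethyliminophosphorane | C=C/C=C/C(C)=C/[C@H](C)[C@H]3C[C@@H](OC)C[C@@H](C[C@H]4O[C@@H](C[C@@H](C)/C=C/C(C)=C/C[C@@H](OC(N)=O)C[C@H](O)CN=P(C)(C)C)[C@](C)(O)C[C@@H]4C)O3 | intermediate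
50 | C29 primary amine | C=C/C=C/C(C)=C/[C@H](C)[C@H]3C[C@@H](OC)C[C@@H](C[C@H]4O[C@@H](C[C@@H](C)/C=C/C(C)=C/C[C@@H](OC(N)=O)C[C@H](O)CN)[C@](C)(O)C[C@@H]4C)O3 | intermediate
51 | CNP0220268.1 | C=C/C=C/C(C)=C/[C@H](C)[C@H]1C[C@@H](OC)C[C@@H](C[C@H]2O[C@@H](C[C@@H](C)/C=C/C(C)=C/C[C@H](C[C@H](O)CNC(=O)C(=C)OC)OC(N)=O)[C@](C)(O)C[C@@H]2C)O1 | target

## Step count and risks

Total: 38 steps. Longest linear sequence: 31 steps (steps 1–23, 30–36 and 38); steps 24–29 and step 37 are side branches.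

**Step 14.** The ketyl may be reduced on to the alcohol or may dimerise before it cyclises, or the chair may not discriminate fully at C17. Fallback, from aldehyde 17 back to 20: the aldehyde ketyl, which cyclises faster than a ketone ketyl, is closed with SmI2/MeOH in THF to the ring B secondary alcohol F1 (hydroxyl trans to the C19 arm). Dess–Martin oxidation gives the ring B ketone F2. MeLi in the presence of MeAl(OC6H2-2,6-tBu2-4-Me)2 in toluene at −78 °C then adds methyl axially to the complexed ketone and returns to 20. The quaternary centre is thus set by a polar, Lewis acid-directed addition instead of by ketyl geometry.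

**Step 20.** Methyl may be delivered to the α-carbon (linear SN2 product) or to the wrong face of C20. Fallback, from aldehyde 22 back to alcohol 28, with auxiliary control:
- Wittig methylenation (Ph3P=CH2) gives the terminal alkene F3.
- 9-BBN then H2O2/NaOAc gives the primary alcohol F4.
- Dess–Martin oxidation gives the one-carbon-longer aldehyde F5.
- Condensation with (S)-1-amino-2-(methoxymethyl)pyrrolidine gives the hydrazone F6.
- LiN(iPr)2 then MeI gives the C20-methylated hydrazone F7, with the face fixed by the chelated azaenolate.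
- Ozonolysis of the C=N bond gives the α-methyl aldehyde F8, which NaBH4 reduces in the same flask to 28.

**Step 30.** The adducts may collapse with incomplete E selectivity, or the sulfonyl anion may deprotonate the enal at C25 instead of adding. Fallback, from alkene 26 and enal 38 back to 39, by metathesis instead of carbonyl olefination: Wittig methylenation of 38 (Ph3P=CH2) gives the 2-methyl-1,3-diene F9. Cross-metathesis of F9 with 26 using the second-generation Hoveyda–Grubbs catalyst RuCl2(H2IMes)(=CH-C6H4-2-OiPr) in CH2Cl2 at 40 °C joins the two monosubstituted termini to the (21E)-diene 39; steps 21–23 are then not needed.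

## Further compounds

F1 | step 14 | ring B secondary alcohol (C17 hydroxyl trans to the C19 arm, no C17 methyl) | CC(C)(C)[Si](c1ccccc1)(c2ccccc2)OC[C@H](C)[C@H]3C[C@@H](OC)C[C@@H](C[C@H]4O[C@@H](CC(=O)OCC)[C@H](O)C[C@@H]4C)O3
F2 | step 14 | ring B C17 ketone | CC(C)(C)[Si](c1ccccc1)(c2ccccc2)OC[C@H](C)[C@H]3C[C@@H](OC)C[C@@H](C[C@H]4O[C@@H](CC(=O)OCC)C(=O)C[C@@H]4C)O3
F3 | step 20 | C20=C21 terminal alkene | CC(C)(C)[Si](c1ccccc1)(c2ccccc2)OC[C@H](C)[C@H]3C[C@@H](OC)C[C@@H](C[C@H]4O[C@@H](CC=C)[C@](C)(O[Si](CC)(CC)CC)C[C@@H]4C)O3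
F4 | step 20 | C21 primary alcohol without C20 methyl | CC(C)(C)[Si](c1ccccc1)(c2ccccc2)OC[C@H](C)[C@H]3C[C@@H](OC)C[C@@H](C[C@H]4O[C@@H](CCCO)[C@](C)(O[Si](CC)(CC)CC)C[C@@H]4C)O3
F5 | step 20 | C21 aldehyde without C20 methyl | CC(C)(C)[Si](c1ccccc1)(c2ccccc2)OC[C@H](C)[C@H]3C[C@@H](OC)C[C@@H](C[C@H]4O[C@@H](CCC=O)[C@](C)(O[Si](CC)(CC)CC)C[C@@H]4C)O3
F6 | step 20 | C21 hydrazone of (S)-1-amino-2-(methoxymethyl)pyrrolidine | CC(C)(C)[Si](c1ccccc1)(c2ccccc2)OC[C@H](C)[C@H]3C[C@@H](OC)C[C@@H](C[C@H]4O[C@@H](CC/C=N/N5CCC[C@H]5COC)[C@](C)(O[Si](CC)(CC)CC)C[C@@H]4C)O3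
F7 | step 20 | C20-methylated hydrazone (20R) | CC(C)(C)[Si](c1ccccc1)(c2ccccc2)OC[C@H](C)[C@H]3C[C@@H](OC)C[C@@H](C[C@H]4O[C@@H](C[C@@H](C)/C=N/N5CCC[C@H]5COC)[C@](C)(O[Si](CC)(CC)CC)C[C@@H]4C)O3
F8 | step 20 | C20-methyl C21 aldehyde (20R) | CC(C)(C)[Si](c1ccccc1)(c2ccccc2)OC[C@H](C)[C@H]3C[C@@H](OC)C[C@@H](C[C@H]4O[C@@H](C[C@@H](C)C=O)[C@](C)(O[Si](CC)(CC)CC)C[C@@H]4C)O3
F9 | step 30 | (3E,6R,8S)-9-azido-3-methyl-6-[(triethylsilyl)oxy]-8-[(triisopropylsilyl)oxy]nona-1,3-diene | C=C/C(C)=C/C[C@@H](O[Si](CC)(CC)CC)C[C@H](O[Si](C(C)C)(C(C)C)C(C)C)CN=[N+]=[N-]
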